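**Plan**

- Retrosynthesis: the C2=C3 double bond of the pyranone ring is traced back to a C3 tertiary alcohol (loss of water). The C3–C4 bond is cut next, then the O1–C2 ether bond, and last the C–Br bond of a phenacyl bromide.
- Enabling feature: in ring C the carbonyl carbon C4 (on ring A) and the B-ring-bearing carbon C3 are neighbours. At the open-chain stage both are carbonyl carbons, the A-ring formyl carbon and the B-ring aryl ketone carbon, joined through O1–C2, so reversing the polarity of the formyl carbon joins them.
- Forward: acetophenone 1 is brominated to 2, phenol 3 is alkylated to lay down O1–C2 (4), a carbene-catalysed benzoin reaction closes ring C at C3–C4 (5), and dehydration through chlorosulfite 6 installs C2=C3 (7).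
- Stereochemistry: the target is achiral. The C3 carbinol centre of 5 is made as a racemate and is destroyed in the last step.

Key step: step 3

Remark: the target contains no stereogenic element, so the single-enantiomer requirement is met by the achiral structure itself.
Remark: catalyst-bound species of the carbene cycle in step 3 are treated as mechanism and are not numbered; the stoichiometric chlorosulfite of step 4 is numbered.

**Step 1**
Reactants: 1 1-(2,3,4-trimethoxyphenyl)ethanone
Product: 2 2-bromo-1-(2,3,4-trimethoxyphenyl)ethanone
Conditions: CuBr2 (2.1 equiv), EtOAc/CHCl3 1:1, reflux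
Reagents that add atoms: copper(II) bromide, Br[Cu]Br
Why: Copper(II) bromide α-bromination of an aryl methyl ketone (King–Ostrum conditions): the copper-bound enol of the acetyl group is brominated while the electron-rich trimethoxyarene, which free bromine would attack, is left alone, and the monobromide enolises too slowly to go on to the dibromide.

**Step 2**
Reactants: 2 2-bromo-1-(2,3,4-trimethoxyphenyl)ethanone; 3 2-hydroxy-4,5-dimethoxybenzaldehyde
Product: 4 4,5-dimethoxy-2-[2-oxo-2-(2,3,4-trimethoxyphenyl)ethoxy]benzaldehyde
Conditions: K2CO3 (1.2 equiv), acetone, 0 °C to rt, no heating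
Reagents that add atoms: none
Why: Williamson ether synthesis: the phenoxide of 3, acidified by its ortho formyl group, displaces bromide from the SN2-reactive phenacyl bromide 2, and mild carbonate base without heating keeps the product ether from enolising and condensing onto its own aldehyde (Rap–Stoermer benzofuran formation).

**Step 3**
Reactants: 4 4,5-dimethoxy-2-[2-oxo-2-(2,3,4-trimethoxyphenyl)ethoxy]benzaldehyde
Product: 5 (±)-3-hydroxy-6,7-dimethoxy-3-(2,3,4-trimethoxyphenyl)chroman-4-one
Conditions: 2-(pentafluorophenyl)-6,7-dihydro-5H-pyrrolo[2,1-c][1,2,4]triazol-2-ium tetrafluoroborate (10 mol%), Et3N (10 mol%), degassed THF, rt, Ar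
Reagents that add atoms: none
Why: Et3N frees the triazolylidene, which adds to the formyl group of 4; proton transfer gives the Breslow enaminol, whose former formyl carbon (the future C4) is now nucleophilic and attacks the tethered aryl ketone carbon (the future C3), after which the adduct collapses to release the carbene and the α-hydroxy ketone 5. The closest known reaction type is the NHC-catalysed intramolecular crossed aldehyde–ketone benzoin reaction of 2-(2-oxoalkoxy)benzaldehydes, which gives 3-hydroxychroman-4-ones, 3-aryl examples included. The pyranone ring closes by 6-exo-trig attack on the ketone C=O, forming the C3–C4 bond. The C3 carbinol centre arises as a racemate because catalyst and substrate are achiral, and no control is sought since C3 becomes sp2 in step 4. The step needs the crossed intramolecular mode to win over aldehyde homo-benzoin and over aldol closure at the O–CH2–CO methylene. Only the aldehyde can form a Breslow intermediate, the ortho O–CH2 tether makes six-membered closure faster than any bimolecular path, and a substoichiometric tertiary amine keeps the enolate concentration negligible.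

**Step 4**
Reactants: 5 (±)-3-hydroxy-6,7-dimethoxy-3-(2,3,4-trimethoxyphenyl)chroman-4-one
Product: 7 6,7,2',3',4'-pentamethoxyisoflavone (6,7-dimethoxy-3-(2,3,4-trimethoxyphenyl)-4H-chromen-4-one), via chlorosulfite ester 6 (not isolated)
Conditions: SOCl2 (1.5 equiv), pyridine (4 equiv), CH2Cl2, 0 °C to rt
Reagents that add atoms: none
Why: Thionyl chloride–pyridine dehydration of a tertiary alcohol, as used for tertiary α-ketols: the chlorosulfite 6 loses SO2 and chloride while pyridine removes a proton from C2, the only carbon next to C3 that carries hydrogen, so the conjugated chromone C2=C3 is the sole alkene possible and the C3 stereocentre disappears.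

**Compound list**

1 | 1-(2,3,4-trimethoxyphenyl)ethanone | CC(=O)c1ccc(OC)c(OC)c1OC | starting material
2 | 2-bromo-1-(2,3,4-trimethoxyphenyl)ethanone | BrCC(=O)c1ccc(OC)c(OC)c1OC | intermediate
3 | 2-hydroxy-4,5-dimethoxybenzaldehyde | COc1cc(O)c(C=O)cc1OC | starting material
4 | 4,5-dimethoxy-2-[2-oxo-2-(2,3,4-trimethoxyphenyl)ethoxy]benzaldehyde | O=Cc1cc(OC)c(OC)cc1OCC(=O)c1ccc(OC)c(OC)c1OC | intermediate
5 | (±)-3-hydroxy-6,7-dimethoxy-3-(2,3,4-trimethoxyphenyl)chroman-4-one (racemic) | COc1cc2OCC(O)(c3ccc(OC)c(OC)c3OC)C(=O)c2cc1OC | intermediate
6 | 6,7-dimethoxy-4-oxo-3-(2,3,4-trimethoxyphenyl)chroman-3-yl chlorosulfite (racemic, not isolated) | COc1cc2OCC(OS(=O)Cl)(c3ccc(OC)c(OC)c3OC)C(=O)c2cc1OC | intermediate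
7 | 6,7,2',3',4'-pentamethoxyisoflavone | COc1cc2occ(-c3ccc(OC)c(OC)c3OC)c(=O)c2cc1OC | target

**Step count**

Total step count: 4. Longest linear sequence: 4 steps (1 → 2 → 4 → 5 → 7); phenol 3 enters at step 2.

**Steps most likely to fail**

Step 3. Addition of the Breslow enaminol to the hindered, electron-rich ortho-methoxyaryl ketone may be slow. Base-induced enolisation of the O–CH2–CO unit and aldol closure onto the formyl group could then take over. The fallback sets out from 4 and forms the same C3–C4 bond reductively, without base. Pinacol cyclisation with SmI2 in THF at −78 °C, with slow addition of 4 at high dilution, should give 6,7-dimethoxy-3-(2,3,4-trimethoxyphenyl)chromane-3,4-diol F1 as a racemic mixture of diastereomers. HMPA is left out so that the aryl ketone ketyl, which would expel the aryloxide, does not form ahead of the aldehyde ketyl. Oxidation of the secondary benzylic C4 alcohol with IBX in DMSO at rt, which does not cleave glycols, would bring the sequence back to the route at 5.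

Step 4. Ionisation at C3 may be followed by chloride capture or by acyloin (α-ketol) rearrangement with ring contraction instead of proton loss from C2. The fallback sets out from 5 and replaces dehydration by deoxygenation and then dehydrogenation. Acetylation (Ac2O, DMAP, Et3N, CH2Cl2) should give 6,7-dimethoxy-4-oxo-3-(2,3,4-trimethoxyphenyl)chroman-3-yl acetate F2. Reductive cleavage of the α-acetoxy group with SmI2 in THF/MeOH at −78 °C should give the isoflavanone 6,7-dimethoxy-3-(2,3,4-trimethoxyphenyl)chroman-4-one F3. DDQ in refluxing dioxane would then dehydrogenate C2–C3 and return to the route at 7.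

Step 2. The ether may react further under the alkylation conditions: enolisation next to the ketone and intramolecular aldol condensation onto the aldehyde would consume it before isolation. The fallback sets out from 2 and forms the O1–C2 bond under neutral conditions. Sodium formate in refluxing aqueous ethanol should displace bromide to give 2-oxo-2-(2,3,4-trimethoxyphenyl)ethyl formate F4, which is solvolysed in the same pot to 2-hydroxy-1-(2,3,4-trimethoxyphenyl)ethanone F5. Mitsunobu etherification of phenol 3 with this alcohol (PPh3, DIAD, THF, 0 °C to rt) would rejoin the route at 4.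

**Further compounds**

F1 | step 3 | 6,7-dimethoxy-3-(2,3,4-trimethoxyphenyl)chromane-3,4-diol (racemic, mixture of diastereomers) | COc1cc2OCC(O)(c3ccc(OC)c(OC)c3OC)C(O)c2cc1OC
F2 | step 4 | 6,7-dimethoxy-4-oxo-3-(2,3,4-trimethoxyphenyl)chroman-3-yl acetate (racemic) | COc1cc2OCC(OC(C)=O)(c3ccc(OC)c(OC)c3OC)C(=O)c2cc1OC
F3 | step 4 | 6,7-dimethoxy-3-(2,3,4-trimethoxyphenyl)chroman-4-one (racemic) | COc1cc2OCC(c3ccc(OC)c(OC)c3OC)C(=O)c2cc1OC
F4 | step 2 | 2-oxo-2-(2,3,4-trimethoxyphenyl)ethyl formate | O=COCC(=O)c1ccc(OC)c(OC)c1OC
F5 | step 2 | 2-hydroxy-1-(2,3,4-trimethoxyphenyl)ethanone | OCC(=O)c1ccc(OC)c(OC)c1OC
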